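**Retrosynthetic overview**
- Last disconnection: the four phenols are carried as MOM acetals. They come off at the very end without disturbing the CH2–O–CH2 bridge.
- Key disconnection: both C3–Br bonds. They are made together on the intact dibenzyl ether by twofold ortho-magnesiation and bromine transfer from 1,2-dibromotetrachloroethane.
- Structural feature used: in ring A and ring B alike (C1 bears CH2, C2 and C3 bear Br, C4 and C5 bear O, C6 bears H), C3 is wedged between C2–Br and C4–O. In a 2-bromo-4,5-dioxygenated precursor, C3–H is therefore the only doubly activated ring hydrogen, and the C4 acetal can hold the metal there.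
- The dibromo ether comes from a Williamson union (benzylic C–O bond) of the alcohol and the bromide made from one aldehyde. That aldehyde derives from 2-bromo-4,5-dimethoxybenzaldehyde, whose C2–Br was placed by electrophilic bromination para to the C5 oxygen.
- No ring is formed at any stage, since both benzene rings are bought, and the molecule has no stereocentre.

Key step: step 6

Assumption: the target is achiral, so no SMILES carries a stereodescriptor. The benzyl alcohol made in step 3 is divided into two equal portions, one for step 4 and one for step 5.

Step 1
Reactants: 1 2-bromo-4,5-dimethoxybenzaldehyde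
Product: 3 2-bromo-4,5-dihydroxybenzaldehyde, via cyclic bromoboronate 2 (not isolated)
Conditions: BBr3 (3 equiv), CH2Cl2, −78 °C → rt; then ice/H2O
Reagents that add atoms: BBr3, BrB(Br)Br (boron and one bromine, in intermediate 2 only; none of its atoms stays in 3)
Why: BBr3-mediated aryl methyl ether cleavage, in which boron binds each methoxy oxygen, bromide takes the methyl group by SN2 and the catechol stays parked as cyclic bromoboronate 2 until water frees it, while the aryl bromide and the aldehyde (merely complexed by the extra BBr3) should come through unchanged.

Step 2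
Reactants: 3 2-bromo-4,5-dihydroxybenzaldehyde; 4 chloromethyl methyl ether
Product: 5 2-bromo-4,5-bis(methoxymethoxy)benzaldehyde
Conditions: 4 (3 equiv), iPr2NEt (4 equiv), CH2Cl2, 0 °C → rt
Reagents that add atoms: chloromethyl methyl ether 4, COCCl
Why: Twofold O-alkylation of the acidic phenols with the very reactive α-chloro ether under a hindered amine base (MOM acetal formation), which leaves aldehyde and aryl bromide alone and installs at C4 the chelating group that step 6 relies on.

Step 3
Reactants: 5 2-bromo-4,5-bis(methoxymethoxy)benzaldehyde
Product: 6 [2-bromo-4,5-bis(methoxymethoxy)phenyl]methanol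
Conditions: NaBH4, MeOH/THF, 0 °C
Reagents that add atoms: none
Why: Borohydride 1,2-reduction of the aromatic aldehyde, to which MOM acetals and the aryl bromide are inert.

Step 4
Reactants: 6 [2-bromo-4,5-bis(methoxymethoxy)phenyl]methanol (one half of the material)
Product: 7 2-bromo-4,5-bis(methoxymethoxy)benzyl bromide
Conditions: CBr4 (1.2 equiv), PPh3 (1.25 equiv), CH2Cl2, 0 °C; short plug of Et3N-deactivated silica
Reagents that add atoms: CBr4, BrC(Br)(Br)Br
Why: Appel reaction, in which the alcohol oxygen is activated as an alkoxyphosphonium ion and displaced by bromide in an SN2 step under practically neutral conditions that the acid-sensitive MOM acetals should tolerate.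

Step 5
Reactants: 6 [2-bromo-4,5-bis(methoxymethoxy)phenyl]methanol (the other half); 7 2-bromo-4,5-bis(methoxymethoxy)benzyl bromide
Product: 9 bis[2-bromo-4,5-bis(methoxymethoxy)benzyl] ether, via sodium alkoxide 8 (not isolated)
Conditions: NaH (1.2 equiv), THF/DMF, 0 °C; then 7, 0 °C → rt
Reagents that add atoms: NaH, [Na+].[H-] (sodium, in intermediate 8 only; none of its atoms stays in 9)
Why: Williamson ether synthesis, in which the primary alkoxide 8 displaces bromide from the unhindered benzylic carbon of 7 by SN2, no β-hydrogen is available for elimination, and aryl bromides and acetals are stable to alkoxide at room temperature.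

Step 6
Reactants: 9 bis[2-bromo-4,5-bis(methoxymethoxy)benzyl] ether; 10 1,2-dibromotetrachloroethane
Product: 12 bis[2,3-dibromo-4,5-bis(methoxymethoxy)benzyl] ether, via bis(arylmagnesium chloride) 11 (not isolated)
Conditions: TMPMgCl·LiCl (3.0 equiv), THF, −15 → 0 °C (conversion followed by D2O quench of aliquots); then 10 (3.5 equiv) in THF, −30 °C → rt; aq. NH4Cl
Reagents that add atoms: 1,2-dibromotetrachloroethane 10, ClC(Cl)(Br)C(Cl)(Cl)Br (one bromine per ring); TMPMgCl·LiCl, CC1(C)CCCC(C)(C)N1[Mg]Cl.[Li+].[Cl-] (MgCl, in intermediate 11 only)
Why: Directed ortho-magnesiation followed by electrophilic bromination: the TMP amide of TMPMgCl·LiCl, pre-complexed to the acetal oxygens of the C4 MOM group, removes the C3 proton of each ring, which is the most acidic ring hydrogen because the inductively withdrawing C2 bromine and C4 oxygen flank it, and leaves bis(arylmagnesium chloride) 11. Each C3–Mg bond then attacks a bromine atom of 10, and the 2-bromotetrachloroethyl anion so formed collapses to tetrachloroethene and bromide, so the two new C3–Br bonds form without free Br2 or acid that could touch the acetals. The closest known reaction type is the magnesiation of halo- and alkoxy-substituted arenes and heteroarenes with LiCl-solubilised TMP magnesium amides and quenching with 10. No ring is closed and no stereocentre is created. The step needs C3 over C6 and over the four benzylic hydrogens: C6–H has only one oxygen neighbour and no halogen, and the benzylic C–H bonds lie beyond the reach of a magnesium amide, so neither C6 metalation nor a [1,2]-Wittig rearrangement of the dibenzyl ether should compete. The covalent C–Mg bond should keep the ortho-bromoaryl metal from losing MgBrCl to an aryne or from halogen migration at or below 0 °C, an amide base cannot undergo Br/Mg exchange at C2, and the CH2OCH2 spacer insulates the rings so that the second magnesiation should run like the first.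

Step 7
Reactants: 12 bis[2,3-dibromo-4,5-bis(methoxymethoxy)benzyl] ether
Product: 13 bis(2,3-dibromo-4,5-dihydroxybenzyl) ether
Conditions: TFA/CH2Cl2 (1:9), N2, 0 °C → rt; H2O wash, no base and no alcohol solvent in work-up or purification
Reagents that add atoms: none
Why: Acid-catalysed acetal cleavage, in which protonation of each MOM acetal releases the phenol and a methoxymethyl cation that ends as formaldehyde and methanol on the water wash, trifluoroacetate is too poor a nucleophile to open the dibenzyl ether (whose ionisation is slowed by two electron-withdrawing bromines per ring), and keeping base and alcohols out of the work-up closes the quinone-methide solvolysis path of the free para-hydroxybenzyl ether.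

**Compound list**
1 | 2-bromo-4,5-dimethoxybenzaldehyde | COc1cc(Br)c(C=O)cc1OC | starting material
2 | 2,6-dibromo-1,3,2-benzodioxaborole-5-carbaldehyde (cyclic bromoboronate, not isolated) | O=Cc1cc2OB(Br)Oc2cc1Br | intermediate
3 | 2-bromo-4,5-dihydroxybenzaldehyde | O=Cc1cc(O)c(O)cc1Br | intermediate
4 | chloromethyl methyl ether | COCCl | starting material
5 | 2-bromo-4,5-bis(methoxymethoxy)benzaldehyde | COCOc1cc(Br)c(C=O)cc1OCOC | intermediate
6 | [2-bromo-4,5-bis(methoxymethoxy)phenyl]methanol | COCOc1cc(Br)c(CO)cc1OCOC | intermediate
7 | 2-bromo-4,5-bis(methoxymethoxy)benzyl bromide | COCOc1cc(Br)c(CBr)cc1OCOC | intermediate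
8 | sodium [2-bromo-4,5-bis(methoxymethoxy)phenyl]methanolate (not isolated) | COCOc1cc(Br)c(C[O-])cc1OCOC.[Na+] | intermediate
9 | bis[2-bromo-4,5-bis(methoxymethoxy)benzyl] ether | COCOc1cc(Br)c(COCc2cc(OCOC)c(OCOC)cc2Br)cc1OCOC | intermediate
10 | 1,2-dibromotetrachloroethane | ClC(Cl)(Br)C(Cl)(Cl)Br | starting material
11 | bis[2-bromo-3-(chloromagnesio)-4,5-bis(methoxymethoxy)benzyl] ether (not isolated) | COCOc1cc(COCc2cc(OCOC)c(OCOC)c([Mg]Cl)c2Br)c(Br)c([Mg]Cl)c1OCOC | intermediate
12 | bis[2,3-dibromo-4,5-bis(methoxymethoxy)benzyl] ether | COCOc1cc(COCc2cc(OCOC)c(OCOC)c(Br)c2Br)c(Br)c(Br)c1OCOC | intermediate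
13 | bis(2,3-dibromo-4,5-dihydroxybenzyl) ether | Oc1cc(COCc2cc(O)c(O)c(Br)c2Br)c(Br)c(Br)c1O | target

Total step count: 7
Longest linear sequence: 7 steps (1 → 3 → 5 → 6 → 7 → 9 → 12 → 13)

**Steps most likely to fail**

**Step 6.** Deprotonation of two electron-rich rings by a mild amide may be slow or may stop after one ring. Metalation may also leak to C6, and warming to force conversion invites loss of MgBrCl from the ortho-bromoaryl metal.

The fallback brings the C3 bromine in as an electrophile on the monomer instead of through a carbanion. It sets out from 3 and returns at 12.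
- Catechol aldehyde 3 is treated with Br2 (1 equiv) in AcOH at rt. The free C4 hydroxyl (ortho director) and the formyl group (meta director) point to the same carbon, which should give 2,3-dibromo-4,5-dihydroxybenzaldehyde F1.
- Reagent 4 with iPr2NEt in CH2Cl2 should give 2,3-dibromo-4,5-bis(methoxymethoxy)benzaldehyde F2.
- NaBH4 in MeOH should give [2,3-dibromo-4,5-bis(methoxymethoxy)phenyl]methanol F3.
- Half of this alcohol is converted with CBr4/PPh3 into 2,3-dibromo-4,5-bis(methoxymethoxy)benzyl bromide F4.
- The other half is deprotonated with NaH to sodium [2,3-dibromo-4,5-bis(methoxymethoxy)phenyl]methanolate F5, which displaces bromide from F4 and delivers 12.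

**Step 7.** Several things may go wrong here:
- acid-induced ionisation of the benzylic C–O bond, assisted by the para oxygen
- capture of the liberated methoxymethyl cation at C6
- closure of a methylene acetal between neighbouring oxygens
- incomplete removal of the hindered C4 acetal

The fallback avoids Brønsted acid by going through silyl ethers. It sets out from 12 and returns at 13. TMSOTf and 2,2'-bipyridyl in CH3CN (0 °C → rt) should exchange each aryl MOM acetal for a silyl ether, giving bis[2,3-dibromo-4,5-bis(trimethylsilyloxy)benzyl] ether F6. Addition of water at neutral pH should then hydrolyse the four aryl silyl ethers to 13.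

**Step 4.** The electron-rich benzylic bromide may self-alkylate or hydrolyse during isolation, and traces of HBr may cause acetal loss.

The fallback avoids any isolated halide and merges steps 4 and 5. It sets out from 6 and returns at 9. All of 6 is converted with NaH in THF into alkoxide 8, and TsCl (0.5 equiv) is added at 0 °C. Half of the alkoxide should then be sulfonylated to 2-bromo-4,5-bis(methoxymethoxy)benzyl 4-methylbenzenesulfonate F7. This tosylate is not isolated but is displaced in the same flask by the remaining 8 to give 9. The medium stays basic throughout, so the acetals never meet acid.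

**Further compounds**
F1 | step 6 | 2,3-dibromo-4,5-dihydroxybenzaldehyde | O=Cc1cc(O)c(O)c(Br)c1Br
F2 | step 6 | 2,3-dibromo-4,5-bis(methoxymethoxy)benzaldehyde | COCOc1cc(C=O)c(Br)c(Br)c1OCOC
F3 | step 6 | [2,3-dibromo-4,5-bis(methoxymethoxy)phenyl]methanol | COCOc1cc(CO)c(Br)c(Br)c1OCOC
F4 | step 6 | 2,3-dibromo-4,5-bis(methoxymethoxy)benzyl bromide | COCOc1cc(CBr)c(Br)c(Br)c1OCOC
F5 | step 6 | sodium [2,3-dibromo-4,5-bis(methoxymethoxy)phenyl]methanolate | COCOc1cc(C[O-])c(Br)c(Br)c1OCOC.[Na+]
F6 | step 7 | bis[2,3-dibromo-4,5-bis(trimethylsilyloxy)benzyl] ether | C[Si](C)(C)Oc1cc(COCc2cc(O[Si](C)(C)C)c(O[Si](C)(C)C)c(Br)c2Br)c(Br)c(Br)c1O[Si](C)(C)C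
F7 | step 4 | 2-bromo-4,5-bis(methoxymethoxy)benzyl 4-methylbenzenesulfonate | COCOc1cc(Br)c(COS(=O)(=O)c2ccc(C)cc2)cc1OCOC
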